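## The problem

The target 29 is a trans-fused drimane. Ring A (C1–C5, C10) carries the gem-dimethyl group on C4. Ring B (C5–C10) carries the ester oxygen on C6, the carboxyl carbon C12 on C8 and the carboxyl carbon C11 on C9; the angular methyl on C10 defines the β face. Read from the SMILES, the five ring B stereocentres are 5S,6R,8S,9S,10S, that is 5α-H, 6β-acyloxy, 8β-carboxyl, 9β-carboxyl and 10β-methyl. The 6β oxygen, the 8β carboxyl and the 10β methyl are all axial on one face, and the 4β methyl adds a fourth. O6 and C12 therefore sit in thermodynamically poor positions, must be placed under kinetic control, and C8 becomes epimerisable as soon as C12 is a carbonyl group. C10 is quaternary and has no handle, so the step that creates it must also fix the absolute configuration. The other centres can then be derived from it, because the angular methyl sends reagents to the α face at C5 and C6 and, with the C8 substituent, at C9. The (2E,4E,6E)-trienoate will not survive strong base, hydride, borane, hydrogenation or saponification, so it has to arrive late and the two carboxyl groups have to be unmasked without hydrolysis. The feature that opens the structure is that C9 is bonded both to C11 and to the quaternary C10, while C6 bears oxygen. If O6 is tied to C11 as a δ-lactone, the atoms C9, C11, O, C6, C5 and C10 form the six-atom array of an ester enolate Claisen rearrangement, so ring B can be closed by making C9–C10 as the C6–O bond is given up.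

## Retrosynthesis

**29 back to 25 (O–tert-butyl bond at C11, oxidation level of C12, O–Si bond).** The trienoate rules out hydrolytic ester cleavage, so C11 is carried as a tert-butyl ester (28) that falls to acid alone. C12 is carried as a silyl ether (25) and raised to the acid only in the second-to-last step through alcohol 26 and the non-isolated aldehyde 27. Keeping C12 at the alcohol level until then avoids an enolisable axial carbonyl on C8 during every basic or reducing step. A tert-butyl ester is preferred to a primary alkyl ester because it resists lactonisation by the freed 12-hydroxyl in 26.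

**25 back to 22 and 23 (acyl C–O bond at O6).** The polyene is attached as the intact acid 23 to the 6β alcohol 22. Attaching it earlier would expose it to borane, hydride and amide base. The precursor loses the only light- and base-sensitive part of the molecule. The forward step must acylate a crowded axial alcohol without moving the double bonds.

**22 back to 18 (C6–O and C5–H bonds).** The 6β alcohol comes from ketone 21 by hydride attack on the open α face, and 21 from the 6α alcohol 20, the hydroboration product of the 5-ene 18. Borane is expected to add from the α face, which sets the trans ring fusion but gives the wrong C6 epimer; the oxidation–reduction pair corrects this. Direct inversion of 20 by substitution is not considered, because the β face of C6 is closed by two axial methyl groups. Epoxide opening would leave an unwanted 5-hydroxyl.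

**18 back to 15 (C9–H bond, ester O–alkyl bond).** The rearrangement can only deliver the C11 carboxyl trans to the C10 methyl. C9 is therefore inverted at the 5-ene stage through the ester enolate 17 of tert-butyl ester 16, by protonation on the α face. Doing this before hydroboration clears the α face of ring B for borane. The tert-butyl group is introduced by O-alkylation, so the hindered acyl carbon of 15 is never attacked.

**15 back to 12 (C9–C10 bond; the key cut).** Cutting C9–C10 and restoring the C6–O bond turns the bicyclic acid 15 into the monocyclic cis lactone 12. A cut of the same bond in an open-chain ester would leave ring B to be closed separately. A cycloaddition cut across C9–C10 and C7–C8 would offer no stereocentre from which to set C10 absolutely. The lactone cut removes a ring, the quaternary centre and two of three stereocentres at once: 12 has only two centres, 1,3-related on a six-membered ring. The forward reaction must pass through a boat and through a tetrasubstituted olefin.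

**12 back to 8 and 9 (C8–H bonds, C8=C9 double bond, acyl C–O bond).** The cis relation in 12 comes from hydrogenation of the unsaturated lactone 11 on the face away from the C6 substituent. Conjugate addition of a C12 unit to an unsubstituted lactone would give the trans isomer. Lactone 11 comes from ring-closing metathesis of acrylate 10, the ester of carbinol 8 and acryloyl chloride 9. This leaves a single stereocentre.

**8 back to 4 and 3 (C6–H bond, C6–C7 bond).** The carbinol centre is set by oxazaborolidine-catalysed reduction of ketone 7, made by oxidising the racemic adduct 6 of β-cyclocitral 4 and the allylzinc reagent 5. A direct enantioselective 2-substituted allylation of this very hindered enal would be one step shorter but less dependable.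

**3 back to 1 (C–Br and O–Si bonds).** Bromide 3 comes from the mono-silyl ether 2 of the symmetrical diol 1.

## Roads not taken

**Alternative 1:** The cut is through C4–C5 and C9–C10, so that both rings form in one step from the open-chain keto ester A1. In the forward step a chiral Lewis acid-assisted Brønsted acid (SnCl4 with one enantiomer of a BINOL monoether) protonates the terminal olefin, the chain folds chair–chair, and the enol carbon C9 terminates the cascade to give the bicyclic keto ester A2. Its merits are real. A1 is one alkylation away from commodity materials, C5, C9 and C10 are set together with the correct relative configuration, and the drimane nucleus is reached in about a third of the steps the chosen plan needs to reach 15. Its weak points lie in what A2 lacks. There is no oxygen and no handle at C6. C12 must be added to the C8 ketone as an axial, contra-thermodynamic substituent. The enantioselectivity of proton-initiated cyclisation with a chelating β-keto ester terminator is uncertain, and O-cyclisation of the enol competes. In step economy to the bicycle this road is clearly better. The chosen plan sets against it that the key step leaves the olefin at C5=C6, where the oxygen is needed, that C12 is carried through with the correct configuration, and that the absolute configuration rests on a ketone reduction.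

**Alternative 2:** The cut is the C8–C12 bond. In the forward step Bu3SnH and an initiator turn the bromomethylsilyl ether A3 into a silylmethyl radical that adds 6-exo to C8 of the unsaturated ester; hydrogen transfer to C9 then gives the cyclic silyl ether A4. This turns the hardest relationship of the target, the syn-axial O6/C12 pair, into an asset. The tether can reach C8 only from the β face, O6 is present from the start, and C9 needs no inversion. In stereochemical certainty at C8 and C9 this road is at least as good as the chosen one, and it avoids the hydroboration–oxidation–reduction detour. Its weakness is that it is a plan for one bond only. A3 already contains both rings, the quaternary centre and the C5, C6 and C10 stereocentres, so a second full strategy is needed to make it as a single enantiomer. After oxidative cleavage of the C–Si bond two hydroxyl groups have to be told apart before the trienoate can be attached. Against the better control at C8 and C9 the chosen plan sets that one step makes ring B, the quaternary centre and the absolute configuration from simple materials, without tin.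

**Alternative 3:** The cut is the C6–C7 bond. In the forward step Bu3SnH and AIBN convert the selenoester A5 into an acyl radical that adds 6-endo to the methylene carbon of the acrylate; reduction of the C8 radical gives the keto diester A6. A6 has the C6 ketone ready for α-face reduction and both carboxyl carbons at the final oxidation level as allyl esters, removable with Pd(PPh3)4 (zerovalent palladium) beside the trienoate. Its end game would be three steps, against nine after the key step here, and in this respect it is clearly superior. The weak points come before and during the key step. A5 carries three contiguous stereocentres (C5, C9, C10) around a quaternary carbon on a monocyclic frame, with no evident way to set C10 absolutely. Its C9 hydrogen is activated by the ester and the acrylate, so double-bond migration threatens. The acyl radical sits on a carbon flanked by two quaternary centres, where decarbonylation competes with ring closure. C8 is set by hydrogen transfer that must come from the α face to give the less stable epimer. The chosen plan accepts a longer end game in exchange for a front end in which only one carbinol centre is made by a reagent and C10 follows from it by a pericyclic chirality transfer.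

Key step: step 9

Assumption: in step 5 the twisted 2,6,6-trimethylcyclohexenyl group is taken to act as the large ketone substituent, so that the (R)-oxazaborolidine gives the (S)-carbinol 8, from which every later centre follows.

## Route

Step 1
Reactants: 1 2-methylenepropane-1,3-diol
Product: 2 2-{[(tert-butyldimethylsilyl)oxy]methyl}prop-2-en-1-ol
Conditions: NaH (1.0 equiv), THF, 0 °C; TBSCl (1.0 equiv), 0 °C to rt
Reagents that add atoms: tert-butyldimethylsilyl chloride (TBSCl), CC(C)(C)[Si](C)(C)Cl
Why: Monosilylation of a symmetrical diol through its sparingly soluble monosodium alkoxide, which should favour the mono-ether; no stereocentre is involved.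

Step 2
Reactants: 2 2-{[(tert-butyldimethylsilyl)oxy]methyl}prop-2-en-1-ol
Product: 3 {[2-(bromomethyl)prop-2-en-1-yl]oxy}(tert-butyl)dimethylsilane
Conditions: CBr4, PPh3, CH2Cl2, 0 °C
Reagents that add atoms: carbon tetrabromide, BrC(Br)(Br)Br
Why: Appel bromination of a primary allylic alcohol under neutral conditions that the silyl ether tolerates.

Step 3
Reactants: 3 {[2-(bromomethyl)prop-2-en-1-yl]oxy}(tert-butyl)dimethylsilane; 4 β-cyclocitral (2,6,6-trimethylcyclohex-1-ene-1-carbaldehyde)
Product: 6 rac-3-{[(tert-butyldimethylsilyl)oxy]methyl}-1-(2,6,6-trimethylcyclohex-1-en-1-yl)but-3-en-1-ol, via allylzinc bromide 5 (not isolated)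
Conditions: Zn dust (activated), THF, 0 °C to rt; then sat. aq NH4Cl
Reagents that add atoms: zinc, [Zn] (carried by 5 only)
Why: Barbier-type allylation; the allylzinc reagent adds 1,2 to the hindered aldehyde through a cyclic six-membered transition state and forms C6–C7. The carbinol is racemic here and is corrected in steps 4 and 5.

Step 4
Reactants: 6 rac-3-{[(tert-butyldimethylsilyl)oxy]methyl}-1-(2,6,6-trimethylcyclohex-1-en-1-yl)but-3-en-1-ol
Product: 7 3-{[(tert-butyldimethylsilyl)oxy]methyl}-1-(2,6,6-trimethylcyclohex-1-en-1-yl)but-3-en-1-one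
Conditions: Dess–Martin periodinane, NaHCO3, CH2Cl2, 0 °C to rt
Reagents that add atoms: none
Why: Buffered Dess–Martin oxidation; the neutral medium should leave the 1,1-disubstituted olefin out of conjugation with the new ketone.

Step 5
Reactants: 7 3-{[(tert-butyldimethylsilyl)oxy]methyl}-1-(2,6,6-trimethylcyclohex-1-en-1-yl)but-3-en-1-one
Product: 8 (1S)-3-{[(tert-butyldimethylsilyl)oxy]methyl}-1-(2,6,6-trimethylcyclohex-1-en-1-yl)but-3-en-1-ol
Conditions: (R)-2-methyl-CBS-oxazaborolidine (0.2 equiv), catecholborane, toluene, −78 °C; MeOH, then 1 M NaOH work-up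
Reagents that add atoms: none
Why: Corey–Bakshi–Shibata reduction; the ketone binds to the catalyst boron anti to the bulky cyclohexenyl group and hydride is delivered within the complex, which sets C6 as S. Catecholborane does not hydroborate the olefins at this temperature.

Step 6
Reactants: 8 (1S)-3-{[(tert-butyldimethylsilyl)oxy]methyl}-1-(2,6,6-trimethylcyclohex-1-en-1-yl)but-3-en-1-ol; 9 acryloyl chloride
Product: 10 (1S)-3-{[(tert-butyldimethylsilyl)oxy]methyl}-1-(2,6,6-trimethylcyclohex-1-en-1-yl)but-3-en-1-yl prop-2-enoate
Conditions: iPr2NEt, DMAP (cat.), CH2Cl2, −20 to 0 °C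
Reagents that add atoms: none
Why: Nucleophile-catalysed O-acylation through the acylpyridinium ion; the C6–O bond is not touched, so the configuration is retained.

Step 7
Reactants: 10 (1S)-3-{[(tert-butyldimethylsilyl)oxy]methyl}-1-(2,6,6-trimethylcyclohex-1-en-1-yl)but-3-en-1-yl prop-2-enoate
Product: 11 (6S)-4-{[(tert-butyldimethylsilyl)oxy]methyl}-6-(2,6,6-trimethylcyclohex-1-en-1-yl)-5,6-dihydro-2H-pyran-2-one
Conditions: second-generation Grubbs catalyst (H2IMes)(PCy3)Cl2Ru=CHPh (5 mol%), toluene (5 mM), 80 °C
Reagents that add atoms: none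
Why: Ring-closing metathesis of an acrylate with a 1,1-disubstituted olefin gives the six-membered unsaturated lactone with loss of ethene; the tetrasubstituted ring olefin is inert to the catalyst.

Step 8
Reactants: 11 (6S)-4-{[(tert-butyldimethylsilyl)oxy]methyl}-6-(2,6,6-trimethylcyclohex-1-en-1-yl)-5,6-dihydro-2H-pyran-2-one
Product: 12 (4S,6S)-4-{[(tert-butyldimethylsilyl)oxy]methyl}-6-(2,6,6-trimethylcyclohex-1-en-1-yl)oxan-2-one (cis)
Conditions: H2 (1 atm), 10% Pd/C, EtOAc, rt
Reagents that add atoms: none
Why: Heterogeneous syn hydrogenation on the face away from the large C6 substituent places the CH2OTBS group cis to it and sets lactone C4 (drimane C8) as S. The hindered tetrasubstituted olefin should not be reduced.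

Step 9
Reactants: 12 (4S,6S)-4-{[(tert-butyldimethylsilyl)oxy]methyl}-6-(2,6,6-trimethylcyclohex-1-en-1-yl)oxan-2-one
Product: 15 (1R,2S,8aR)-2-{[(tert-butyldimethylsilyl)oxy]methyl}-5,5,8a-trimethyl-1,2,3,5,6,7,8,8a-octahydronaphthalene-1-carboxylic acid (drimane: 5-ene/8β-CH2OTBS/9α-CO2H/10β-Me), via silyl ketene acetal 13 (not isolated), via silyl ester 14 (not isolated)
Conditions: LiN(SiMe3)2, TBSCl, HMPA, THF, −78 °C to rt; solvent change to toluene (Et3N 0.1 equiv), 110 °C; then K2CO3, MeOH/H2O, rt, work-up at pH 4
Reagents that add atoms: tert-butyldimethylsilyl chloride (TBSCl), CC(C)(C)[Si](C)(C)Cl (its silyl group is carried by 13 and 14 only and is lost on hydrolysis)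
Why: LiN(SiMe3)2 removes the only acidic hydrogen (on C9) and O-silylation gives the endocyclic silyl ketene acetal 13, in which C9=C11–O–C6–C5=C10 is a 1,5-diene whose ends are held together by C7–C8. On heating, 13 should undergo the Ireland–Claisen [3,3] shift, forming C9–C10 and breaking C6–O to give silyl ester 14, which mild base hydrolyses to 15; the closest known reaction type is the silyl ketene acetal Claisen ring contraction of 6-alkenyl δ-lactones to cyclohexenecarboxylic acids. Ring B closes by ring contraction of the six-membered lactone to the six-membered carbocycle, through a boat transition state shaped like bicyclo[2.2.2]octane, the only geometry the C7–C8 bridge allows. C10 is controlled by C6: the shift is suprafacial on the C6–C5–C10 allyl unit, so C9 arrives on the face that O6 leaves and the (6S) centre becomes the 10β-methyl quaternary centre. C9 is controlled by the ring: C8 is cis to the ring oxygen on the ketene acetal, so the boat puts the carboxyl trans to the C10 methyl (9α), which step 11 corrects; C8 is a spectator and ends β because the lactone is cis. The step needs the pericyclic path to outrun acid-catalysed ionisation of the allylic C6–O bond and needs the tetrasubstituted olefin to react; base-washed glass, a trace of amine, a non-polar solvent and the fact that the bond forms at the methyl-bearing olefin carbon and not at the one flanked by the gem-dimethyl group should secure this. The cis CH2OTBS group and the C10 methyl are pressed together in the boat, so the upper end of the 110–140 °C range may be needed.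

Step 10
Reactants: 15 (1R,2S,8aR)-2-{[(tert-butyldimethylsilyl)oxy]methyl}-5,5,8a-trimethyl-1,2,3,5,6,7,8,8a-octahydronaphthalene-1-carboxylic acid
Product: 16 tert-butyl (1R,2S,8aR)-2-{[(tert-butyldimethylsilyl)oxy]methyl}-5,5,8a-trimethyl-1,2,3,5,6,7,8,8a-octahydronaphthalene-1-carboxylate
Conditions: tBuOC(=NH)CCl3 (2 equiv), CH2Cl2/cyclohexane, rt
Reagents that add atoms: tert-butyl 2,2,2-trichloroacetimidate, CC(C)(C)OC(=N)C(Cl)(Cl)Cl
Why: O-alkylation of the carboxylic acid by the protonated imidate; the tert-butyl group is transferred to oxygen, so the hindered acyl carbon is not attacked and no stereocentre is touched.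

Step 11
Reactants: 16 tert-butyl (1R,2S,8aR)-2-{[(tert-butyldimethylsilyl)oxy]methyl}-5,5,8a-trimethyl-1,2,3,5,6,7,8,8a-octahydronaphthalene-1-carboxylate
Product: 18 tert-butyl (1S,2S,8aR)-2-{[(tert-butyldimethylsilyl)oxy]methyl}-5,5,8a-trimethyl-1,2,3,5,6,7,8,8a-octahydronaphthalene-1-carboxylate (drimane: 5-ene/8β-CH2OTBS/9β-ester/10β-Me), via lithium enolate 17 (not isolated)
Conditions: LiN(iPr)2, THF, −78 to −20 °C; cannulation into 2,6-di-tert-butyl-4-methylphenol, THF, −78 °C
Reagents that add atoms: lithium diisopropylamide, [Li]N(C(C)C)C(C)C (lithium carried by 17 only)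
Why: Ester enolate formation followed by kinetic protonation; allylic 1,3-strain in the exocyclic enolate turns the C8 CH2OTBS group axial on the β face, so the bulky proton donor should approach C9 from the α face, anti to it and to the 10β methyl. This gives 9α-H and the 9β ester (C9 becomes S).

Step 12
Reactants: 18 tert-butyl (1S,2S,8aR)-2-{[(tert-butyldimethylsilyl)oxy]methyl}-5,5,8a-trimethyl-1,2,3,5,6,7,8,8a-octahydronaphthalene-1-carboxylate
Product: 20 tert-butyl (1S,2S,4S,4aS,8aS)-2-{[(tert-butyldimethylsilyl)oxy]methyl}-4-hydroxy-5,5,8a-trimethyldecahydronaphthalene-1-carboxylate (drimane: 5α-H/6α-OH), via 6α-alkylborane 19 (not isolated)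
Conditions: BH3·THF (3 equiv), THF, 0 °C to rt; then 3 M NaOH, 30% H2O2, 0 °C to rt
Reagents that add atoms: borane–tetrahydrofuran, B.C1CCOC1 (boron carried by 19 only); hydrogen peroxide, OO (oxygen of the 6-hydroxyl)
Why: Syn, anti-Markovnikov hydroboration of the trisubstituted 5-ene from the α face, away from the 10β and 4β methyls and the 8β CH2OTBS group, should set 5α-H (trans fusion) and 6α-boron; oxidation proceeds with retention. The tert-butyl ester is reduced by borane only very slowly.

Step 13
Reactants: 20 tert-butyl (1S,2S,4S,4aS,8aS)-2-{[(tert-butyldimethylsilyl)oxy]methyl}-4-hydroxy-5,5,8a-trimethyldecahydronaphthalene-1-carboxylate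
Product: 21 tert-butyl (1S,2S,4aS,8aS)-2-{[(tert-butyldimethylsilyl)oxy]methyl}-5,5,8a-trimethyl-4-oxodecahydronaphthalene-1-carboxylate
Conditions: Dess–Martin periodinane, NaHCO3, CH2Cl2, rt
Reagents that add atoms: none
Why: Dess–Martin oxidation of the equatorial secondary alcohol under buffered conditions that should not enolise C5.

Step 14
Reactants: 21 tert-butyl (1S,2S,4aS,8aS)-2-{[(tert-butyldimethylsilyl)oxy]methyl}-5,5,8a-trimethyl-4-oxodecahydronaphthalene-1-carboxylate
Product: 22 tert-butyl (1S,2S,4R,4aS,8aS)-2-{[(tert-butyldimethylsilyl)oxy]methyl}-4-hydroxy-5,5,8a-trimethyldecahydronaphthalene-1-carboxylate (drimane: 6β-OH)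
Conditions: NaBH4, MeOH/THF, 0 °C
Reagents that add atoms: none
Why: Borohydride reduction; the axial approach from the β face is closed by the 4β and 10β methyls and the 8β CH2OTBS group, so hydride should enter from the α face and give the axial 6β alcohol (C6 = R). The tert-butyl ester is inert.

Step 15
Reactants: 22 tert-butyl (1S,2S,4R,4aS,8aS)-2-{[(tert-butyldimethylsilyl)oxy]methyl}-4-hydroxy-5,5,8a-trimethyldecahydronaphthalene-1-carboxylate; 23 (2E,4E,6E)-octa-2,4,6-trienoic acid
Product: 25 tert-butyl (1S,2S,4R,4aS,8aS)-2-{[(tert-butyldimethylsilyl)oxy]methyl}-5,5,8a-trimethyl-4-{[(2E,4E,6E)-octa-2,4,6-trienoyl]oxy}decahydronaphthalene-1-carboxylate, via mixed anhydride 24 (not isolated)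
Conditions: 23, 2,4,6-trichlorobenzoyl chloride, Et3N, THF, rt; then 22, DMAP, toluene, rt to 60 °C
Reagents that add atoms: 2,4,6-trichlorobenzoyl chloride, O=C(Cl)c1c(Cl)cc(Cl)cc1Cl (carried by 24 only)
Why: Yamaguchi esterification; DMAP transfers the trienoyl group from the mixed anhydride to the axial alcohol through the acylpyridinium ion. The C6–O bond is untouched, so the 6β configuration is retained.

Step 16
Reactants: 25 tert-butyl (1S,2S,4R,4aS,8aS)-2-{[(tert-butyldimethylsilyl)oxy]methyl}-5,5,8a-trimethyl-4-{[(2E,4E,6E)-octa-2,4,6-trienoyl]oxy}decahydronaphthalene-1-carboxylate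
Product: 26 tert-butyl (1S,2S,4R,4aS,8aS)-2-(hydroxymethyl)-5,5,8a-trimethyl-4-{[(2E,4E,6E)-octa-2,4,6-trienoyl]oxy}decahydronaphthalene-1-carboxylate
Conditions: HF·pyridine, pyridine, THF, 0 °C to rt
Reagents that add atoms: none
Why: Fluoride-induced desilylation in a weakly acidic medium; no alkoxide is formed, which should suppress both acyl shift from O6 to O12 and lactonisation onto the tert-butyl ester.

Step 17
Reactants: 26 tert-butyl (1S,2S,4R,4aS,8aS)-2-(hydroxymethyl)-5,5,8a-trimethyl-4-{[(2E,4E,6E)-octa-2,4,6-trienoyl]oxy}decahydronaphthalene-1-carboxylate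
Product: 28 (1S,2S,4R,4aS,8aS)-1-(tert-butoxycarbonyl)-5,5,8a-trimethyl-4-{[(2E,4E,6E)-octa-2,4,6-trienoyl]oxy}decahydronaphthalene-2-carboxylic acid, via aldehyde 27 (not isolated)
Conditions: Dess–Martin periodinane, NaHCO3, CH2Cl2, 0 °C; then NaClO2, NaH2PO4, 2-methylbut-2-ene, tBuOH/H2O, 0 °C to rt
Reagents that add atoms: sodium chlorite, [Na+].[O-]Cl=O (oxygen of the new carboxyl group)
Why: Dess–Martin oxidation to the aldehyde and immediate Pinnick oxidation; both stages are buffered, so the axial aldehyde on C8 should not enolise, and the olefin scavenger keeps hypochlorite from the triene.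

Step 18
Reactants: 28 (1S,2S,4R,4aS,8aS)-1-(tert-butoxycarbonyl)-5,5,8a-trimethyl-4-{[(2E,4E,6E)-octa-2,4,6-trienoyl]oxy}decahydronaphthalene-2-carboxylic acid
Product: 29 (1S,2S,4R,4aS,8aS)-5,5,8a-trimethyl-4-{[(2E,4E,6E)-octa-2,4,6-trienoyl]oxy}decahydronaphthalene-1,2-dicarboxylic acid (CNP0462207.1)
Conditions: CF3CO2H/CH2Cl2 (1:4), 0 °C to rt
Reagents that add atoms: none
Why: Acidolysis of the tert-butyl ester through the tert-butyl cation with loss of 2-methylpropene; the secondary trienoate is stable to anhydrous acid and no stereocentre is involved.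

## Compound list

1 | 2-methylenepropane-1,3-diol | C=C(CO)CO | starting material
2 | 2-{[(tert-butyldimethylsilyl)oxy]methyl}prop-2-en-1-ol | C=C(CO)CO[Si](C)(C)C(C)(C)C | intermediate
3 | {[2-(bromomethyl)prop-2-en-1-yl]oxy}(tert-butyl)dimethylsilane | C=C(CBr)CO[Si](C)(C)C(C)(C)C | intermediate
4 | β-cyclocitral (2,6,6-trimethylcyclohex-1-ene-1-carbaldehyde) | CC1=C(C=O)C(C)(C)CCC1 | starting material
5 | (2-{[(tert-butyldimethylsilyl)oxy]methyl}prop-2-en-1-yl)zinc bromide | C=C(C[Zn]Br)CO[Si](C)(C)C(C)(C)C | intermediate (not isolated)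
6 | rac-3-{[(tert-butyldimethylsilyl)oxy]methyl}-1-(2,6,6-trimethylcyclohex-1-en-1-yl)but-3-en-1-ol | C=C(CO[Si](C)(C)C(C)(C)C)CC(O)C1=C(C)CCCC1(C)C | intermediate
7 | 3-{[(tert-butyldimethylsilyl)oxy]methyl}-1-(2,6,6-trimethylcyclohex-1-en-1-yl)but-3-en-1-one | C=C(CO[Si](C)(C)C(C)(C)C)CC(=O)C1=C(C)CCCC1(C)C | intermediate
8 | (1S)-3-{[(tert-butyldimethylsilyl)oxy]methyl}-1-(2,6,6-trimethylcyclohex-1-en-1-yl)but-3-en-1-ol | C=C(CO[Si](C)(C)C(C)(C)C)C[C@H](O)C1=C(C)CCCC1(C)C | intermediate
9 | acryloyl chloride | C=CC(Cl)=O | starting material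
10 | (1S)-3-{[(tert-butyldimethylsilyl)oxy]methyl}-1-(2,6,6-trimethylcyclohex-1-en-1-yl)but-3-en-1-yl prop-2-enoate | C=CC(=O)O[C@@H](CC(=C)CO[Si](C)(C)C(C)(C)C)C1=C(C)CCCC1(C)C | intermediate
11 | (6S)-4-{[(tert-butyldimethylsilyl)oxy]methyl}-6-(2,6,6-trimethylcyclohex-1-en-1-yl)-5,6-dihydro-2H-pyran-2-one | O=C1C=C(CO[Si](C)(C)C(C)(C)C)C[C@@H](C2=C(C)CCCC2(C)C)O1 | intermediate
12 | (4S,6S)-4-{[(tert-butyldimethylsilyl)oxy]methyl}-6-(2,6,6-trimethylcyclohex-1-en-1-yl)oxan-2-one (cis) | O=C1C[C@@H](CO[Si](C)(C)C(C)(C)C)C[C@@H](C2=C(C)CCCC2(C)C)O1 | intermediate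
13 | tert-butyl{[(2S,4S)-4-{[(tert-butyldimethylsilyl)oxy]methyl}-2-(2,6,6-trimethylcyclohex-1-en-1-yl)-3,4-dihydro-2H-pyran-6-yl]oxy}dimethylsilane (silyl ketene acetal of 12) | CC(C)(C)[Si](C)(C)OC1=C[C@@H](CO[Si](C)(C)C(C)(C)C)C[C@@H](C2=C(C)CCCC2(C)C)O1 | intermediate (not isolated)
14 | tert-butyldimethylsilyl (1R,2S,8aR)-2-{[(tert-butyldimethylsilyl)oxy]methyl}-5,5,8a-trimethyl-1,2,3,5,6,7,8,8a-octahydronaphthalene-1-carboxylate | C1=C2C(C)(C)CCC[C@]2(C)[C@H](C(=O)O[Si](C)(C)C(C)(C)C)[C@@H](CO[Si](C)(C)C(C)(C)C)C1 | intermediate (not isolated)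
15 | (1R,2S,8aR)-2-{[(tert-butyldimethylsilyl)oxy]methyl}-5,5,8a-trimethyl-1,2,3,5,6,7,8,8a-octahydronaphthalene-1-carboxylic acid (12-silyloxydrim-5-en-11-oic acid; 8β-CH2OTBS, 9α-CO2H, 10β-Me) | C1=C2C(C)(C)CCC[C@]2(C)[C@H](C(=O)O)[C@@H](CO[Si](C)(C)C(C)(C)C)C1 | intermediate
16 | tert-butyl (1R,2S,8aR)-2-{[(tert-butyldimethylsilyl)oxy]methyl}-5,5,8a-trimethyl-1,2,3,5,6,7,8,8a-octahydronaphthalene-1-carboxylate | C1=C2C(C)(C)CCC[C@]2(C)[C@H](C(=O)OC(C)(C)C)[C@@H](CO[Si](C)(C)C(C)(C)C)C1 | intermediate
17 | lithium enolate of 16 (C9=C11, O-lithium, O-tert-butyl) | C1=C2C(C)(C)CCC[C@]2(C)C(=C(O[Li])OC(C)(C)C)[C@@H](CO[Si](C)(C)C(C)(C)C)C1 | intermediate (not isolated)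
18 | tert-butyl (1S,2S,8aR)-2-{[(tert-butyldimethylsilyl)oxy]methyl}-5,5,8a-trimethyl-1,2,3,5,6,7,8,8a-octahydronaphthalene-1-carboxylate (9β ester) | C1=C2C(C)(C)CCC[C@]2(C)[C@@H](C(=O)OC(C)(C)C)[C@@H](CO[Si](C)(C)C(C)(C)C)C1 | intermediate
19 | 6α-boranyl derivative (R–BH2) of the 5α-H, 8β-CH2OTBS, 9β-CO2tBu drimane | B[C@H]1C[C@H](CO[Si](C)(C)C(C)(C)C)[C@H](C(=O)OC(C)(C)C)[C@@]2(C)CCCC(C)(C)[C@H]12 | intermediate (not isolated)
20 | tert-butyl (1S,2S,4S,4aS,8aS)-2-{[(tert-butyldimethylsilyl)oxy]methyl}-4-hydroxy-5,5,8a-trimethyldecahydronaphthalene-1-carboxylate (6α-OH, 5α-H) | O[C@H]1C[C@H](CO[Si](C)(C)C(C)(C)C)[C@H](C(=O)OC(C)(C)C)[C@@]2(C)CCCC(C)(C)[C@H]12 | intermediate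
21 | tert-butyl (1S,2S,4aS,8aS)-2-{[(tert-butyldimethylsilyl)oxy]methyl}-5,5,8a-trimethyl-4-oxodecahydronaphthalene-1-carboxylate | O=C1C[C@H](CO[Si](C)(C)C(C)(C)C)[C@H](C(=O)OC(C)(C)C)[C@@]2(C)CCCC(C)(C)[C@H]12 | intermediate
22 | tert-butyl (1S,2S,4R,4aS,8aS)-2-{[(tert-butyldimethylsilyl)oxy]methyl}-4-hydroxy-5,5,8a-trimethyldecahydronaphthalene-1-carboxylate (6β-OH) | O[C@@H]1C[C@H](CO[Si](C)(C)C(C)(C)C)[C@H](C(=O)OC(C)(C)C)[C@@]2(C)CCCC(C)(C)[C@H]12 | intermediate
23 | (2E,4E,6E)-octa-2,4,6-trienoic acid | C/C=C/C=C/C=C/C(=O)O | starting material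
24 | (2E,4E,6E)-octa-2,4,6-trienoic 2,4,6-trichlorobenzoic anhydride | C/C=C/C=C/C=C/C(=O)OC(=O)c1c(Cl)cc(Cl)cc1Cl | intermediate (not isolated)
25 | tert-butyl (1S,2S,4R,4aS,8aS)-2-{[(tert-butyldimethylsilyl)oxy]methyl}-5,5,8a-trimethyl-4-{[(2E,4E,6E)-octa-2,4,6-trienoyl]oxy}decahydronaphthalene-1-carboxylate | C/C=C/C=C/C=C/C(=O)O[C@@H]1C[C@H](CO[Si](C)(C)C(C)(C)C)[C@H](C(=O)OC(C)(C)C)[C@@]2(C)CCCC(C)(C)[C@H]12 | intermediate
26 | tert-butyl (1S,2S,4R,4aS,8aS)-2-(hydroxymethyl)-5,5,8a-trimethyl-4-{[(2E,4E,6E)-octa-2,4,6-trienoyl]oxy}decahydronaphthalene-1-carboxylate | C/C=C/C=C/C=C/C(=O)O[C@@H]1C[C@H](CO)[C@H](C(=O)OC(C)(C)C)[C@@]2(C)CCCC(C)(C)[C@H]12 | intermediate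
27 | tert-butyl (1S,2S,4R,4aS,8aS)-2-formyl-5,5,8a-trimethyl-4-{[(2E,4E,6E)-octa-2,4,6-trienoyl]oxy}decahydronaphthalene-1-carboxylate | C/C=C/C=C/C=C/C(=O)O[C@@H]1C[C@H](C=O)[C@H](C(=O)OC(C)(C)C)[C@@]2(C)CCCC(C)(C)[C@H]12 | intermediate (not isolated)
28 | (1S,2S,4R,4aS,8aS)-1-(tert-butoxycarbonyl)-5,5,8a-trimethyl-4-{[(2E,4E,6E)-octa-2,4,6-trienoyl]oxy}decahydronaphthalene-2-carboxylic acid | C/C=C/C=C/C=C/C(=O)O[C@@H]1C[C@H](C(=O)O)[C@H](C(=O)OC(C)(C)C)[C@@]2(C)CCCC(C)(C)[C@H]12 | intermediate
29 | (1S,2S,4R,4aS,8aS)-5,5,8a-trimethyl-4-{[(2E,4E,6E)-octa-2,4,6-trienoyl]oxy}decahydronaphthalene-1,2-dicarboxylic acid (CNP0462207.1) | C/C=C/C=C/C=C/C(=O)O[C@@H]1C[C@H](C(=O)O)[C@H](C(=O)O)[C@@]2(C)CCCC(C)(C)[C@H]12 | target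

## Step count and least certain steps

Total step count: 18. Longest linear sequence: 18 steps, from 1 to 29 (4, 9 and 23 enter as purchased materials).

**Step 9 (key step).** The most likely failure is that the rearrangement is slowed by the tetrasubstituted olefin and by the contact between the cis CH2OTBS group and the C10 methyl in the boat. Decay of the silyl ketene acetal then takes over: O-to-C silyl migration, or acid-catalysed ionisation of the allylic C6–O bond with elimination. The fallback keeps the same bond formation but uses a thermally robust cyclic enol ether in place of the silyl ketene acetal. It sets out from 12. Reduction with iBu2AlH (CH2Cl2, −78 °C) would give the lactol F1, and dehydration with MsCl/Et3N the 3,4-dihydro-2H-pyran F2. Thermolysis of F2 in base-washed glass (toluene, sealed, about 200 °C) is the known Claisen ring contraction of 2-alkenyl dihydropyrans and should give, through the same boat, the aldehyde F3. Pinnick oxidation of F3 (NaClO2, NaH2PO4, 2-methylbut-2-ene) returns to the route at 15.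

**Step 11.** The most likely failure is incomplete removal of the C9 hydrogen, which lies on the β face between the C10 methyl and the C8 substituent; warming the tert-butyl ester enolate to force deprotonation would lead to loss of tert-butoxide. Delivery of the proton on both faces is the second risk. The fallback generates the same enolate without deprotonation. It sets out from 15. 1-Chloro-N,N,2-trimethylprop-1-en-1-amine would give the acid chloride F4, and Et3N the hindered ketene F5. Addition of LiOtBu to F5 (THF, −78 °C) gives 17, which is protonated as in step 11, returning to the route at 18 and bypassing step 10.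

**Step 15.** The most likely failure is that acyl transfer to the 6β hydroxyl is too slow, because the 4β and 10β methyls and the 8β CH2OTBS group all flank it; forcing conditions would move the triene out of conjugation or scramble its geometry through a ketene or dienolate. The fallback attaches a small acyl group first and builds the triene afterwards. It sets out from 22. Bromoacetyl bromide and pyridine would give the bromoacetate F6, and triethyl phosphite (Arbuzov reaction) the phosphonoacetate F7. Horner–Wadsworth–Emmons reaction of F7 with (2E,4E)-hexa-2,4-dienal (LiCl, DBU, MeCN) forms the 2E double bond and returns to the route at 25.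

**Step 12.** The most likely failure is sluggish addition of borane to the hindered 5-ene, which gives time for reduction of the ester, or partial attack on the β face. The fallback replaces hydroboration by epoxidation and anti-Markovnikov reductive opening. It sets out from 18. mCPBA (NaHCO3, CH2Cl2) should give, again from the α face, the 5α,6α-epoxide F8. Cp2TiCl (trivalent titanium, from Cp2TiCl2 and Mn dust) with 1,4-cyclohexadiene in THF opens F8 to the tertiary C5 radical, which takes hydrogen on the α face, returning to the route at 20.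

**Step 8.** The most likely failure is hydrogenolysis of an allylic C–O bond on palladium (the lactone C6–O bond next to the ring olefin, or the C12–O bond next to the enoate), or incomplete face selectivity. The fallback changes the mechanism to 1,4-hydride addition with a copper hydride: [(Ph3P)CuH]6, or Cu(OAc)2 with a chiral bisphosphine and polymethylhydrosiloxane, the ligand enantiomer being chosen to reinforce the substrate bias. It leads from 11 directly to 12, cannot cleave C–O bonds, and makes no new compound (F0).

**Step 5.** The most likely failure is slow catalysed reduction of the twisted, hindered ketone, so that uncatalysed reduction erodes the enantiomeric purity; migration of the β,γ-olefin into conjugation under Lewis acid is the second risk. The fallback avoids ketone 7 and resolves the carbinol. It sets out from 6. Esterification with (S)-2-methoxy-2-phenylacetic acid (DCC, DMAP) would give the diastereomeric esters F9 (from the S carbinol) and F10 (from the R carbinol), which are separated by chromatography. Reductive cleavage of F9 with iBu2AlH returns to the route at 8.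

## Further compounds

F1 | step 9 | (4S,6S)-4-{[(tert-butyldimethylsilyl)oxy]methyl}-6-(2,6,6-trimethylcyclohex-1-en-1-yl)oxan-2-ol (lactol, anomeric mixture) | OC1C[C@@H](CO[Si](C)(C)C(C)(C)C)C[C@@H](C2=C(C)CCCC2(C)C)O1
F2 | step 9 | tert-butyldimethyl{[(2S,4S)-2-(2,6,6-trimethylcyclohex-1-en-1-yl)-3,4-dihydro-2H-pyran-4-yl]methoxy}silane | C1=C[C@@H](CO[Si](C)(C)C(C)(C)C)C[C@@H](C2=C(C)CCCC2(C)C)O1
F3 | step 9 | (1R,2S,8aR)-2-{[(tert-butyldimethylsilyl)oxy]methyl}-5,5,8a-trimethyl-1,2,3,5,6,7,8,8a-octahydronaphthalene-1-carbaldehyde | C1=C2C(C)(C)CCC[C@]2(C)[C@H](C=O)[C@@H](CO[Si](C)(C)C(C)(C)C)C1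
F4 | step 11 | (1R,2S,8aR)-2-{[(tert-butyldimethylsilyl)oxy]methyl}-5,5,8a-trimethyl-1,2,3,5,6,7,8,8a-octahydronaphthalene-1-carbonyl chloride | C1=C2C(C)(C)CCC[C@]2(C)[C@H](C(Cl)=O)[C@@H](CO[Si](C)(C)C(C)(C)C)C1
F5 | step 11 | ketene from F4 (C9=C11=O; 8β-CH2OTBS, 10β-Me, 5-ene) | C1=C2C(C)(C)CCC[C@]2(C)C(=C=O)[C@@H](CO[Si](C)(C)C(C)(C)C)C1
F6 | step 15 | tert-butyl (1S,2S,4R,4aS,8aS)-4-(2-bromoacetoxy)-2-{[(tert-butyldimethylsilyl)oxy]methyl}-5,5,8a-trimethyldecahydronaphthalene-1-carboxylate | BrCC(=O)O[C@@H]1C[C@H](CO[Si](C)(C)C(C)(C)C)[C@H](C(=O)OC(C)(C)C)[C@@]2(C)CCCC(C)(C)[C@H]12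
F7 | step 15 | tert-butyl (1S,2S,4R,4aS,8aS)-2-{[(tert-butyldimethylsilyl)oxy]methyl}-4-[2-(diethoxyphosphoryl)acetoxy]-5,5,8a-trimethyldecahydronaphthalene-1-carboxylate | CCOP(=O)(OCC)CC(=O)O[C@@H]1C[C@H](CO[Si](C)(C)C(C)(C)C)[C@H](C(=O)OC(C)(C)C)[C@@]2(C)CCCC(C)(C)[C@H]12
F8 | step 12 | tert-butyl 5α,6α-epoxy-12-[(tert-butyldimethylsilyl)oxy]driman-11-oate (8β-CH2OTBS, 9β-ester, 10β-Me) | O1[C@H]2C[C@H](CO[Si](C)(C)C(C)(C)C)[C@H](C(=O)OC(C)(C)C)[C@@]3(C)CCCC(C)(C)[C@]123
F0 | step 8 | none | none
F9 | step 5 | (1S)-3-{[(tert-butyldimethylsilyl)oxy]methyl}-1-(2,6,6-trimethylcyclohex-1-en-1-yl)but-3-en-1-yl (2S)-2-methoxy-2-phenylacetate | CO[C@@H](c1ccccc1)C(=O)O[C@@H](CC(=C)CO[Si](C)(C)C(C)(C)C)C1=C(C)CCCC1(C)C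
F10 | step 5 | (1R)-3-{[(tert-butyldimethylsilyl)oxy]methyl}-1-(2,6,6-trimethylcyclohex-1-en-1-yl)but-3-en-1-yl (2S)-2-methoxy-2-phenylacetate | CO[C@@H](c1ccccc1)C(=O)O[C@H](CC(=C)CO[Si](C)(C)C(C)(C)C)C1=C(C)CCCC1(C)C
A1 | alternative 1 | methyl (6E)-7,11-dimethyl-3-oxododeca-6,10-dienoate | COC(=O)CC(=O)CC/C=C(\C)CCC=C(C)C
A2 | alternative 1 | methyl 8-oxodriman-11-oate (5α-H, 9β-ester, 10β-methyl) | C1CC(=O)[C@H](C(=O)OC)[C@@]2(C)CCCC(C)(C)[C@H]12
A3 | alternative 2 | 2-(trimethylsilyl)ethyl 6β-{[(bromomethyl)dimethylsilyl]oxy}drim-8-en-11-oate | BrC[Si](C)(C)O[C@@H]1CC=C(C(=O)OCC[Si](C)(C)C)[C@@]2(C)CCCC(C)(C)[C@H]12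
A4 | alternative 2 | cyclic 6β-O,12-C dimethylsilylene derivative of 2-(trimethylsilyl)ethyl 8β,9β-driman-11-oate | O1[C@@H]2C[C@H](C[Si]1(C)C)[C@H](C(=O)OCC[Si](C)(C)C)[C@@]3(C)CCCC(C)(C)[C@H]23
A5 | alternative 3 | diallyl 2-methylene-3-[(1R,2S)-1,3,3-trimethyl-2-(phenylselanylcarbonyl)cyclohexyl]butanedioate (C6 selenoester, C8 acrylate, 9β-ester) | C=C(C(=O)OCC=C)[C@H](C(=O)OCC=C)[C@@]1(C)CCCC(C)(C)[C@@H]1C(=O)[Se]c1ccccc1
A6 | alternative 3 | diallyl 6-oxo-8β,9β-drimane-11,12-dioate | O=C1C[C@H](C(=O)OCC=C)[C@H](C(=O)OCC=C)[C@@]2(C)CCCC(C)(C)[C@H]12
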